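- A closed flask keeps its charge (mass balance), so in Thursday's flask ring, substrate and an unseen share always add up to 100 %.

all flasks: temperature 5 °C

| run | substrate | remark | time |
|---|---|---|---|
| Thursday's | 0.40 M | the very flask that is asked about, followed so far |  |
| Wednesday's | 0.20 M | run made earlier |  |
| flask | 0.40 M |  | 8.0 d |

Thursday's run (percent of the substrate charged)

| time / d | ring / % | substrate / % |
|---|---|---|
| 0.500 | 12.8 | 15.4 |
| 1.04 | 22.0 | 13.9 |
| 1.67 | 30.0 | 11.5 |
| 3.00 | 34.8 | 8.8 |
| 6.00 | 32.2 | 2.0 |

Wednesday's run (percent of the substrate charged)

| time / h | ring / % | substrate / % |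
|---|---|---|
| 4.00 | 9.8 | 25.3 |
| 8.00 | 13.7 | 22.1 |
| 15.0 | 20.8 | 19.9 |
| 25.0 | 28.8 | 17.4 |
| 50.0 | 36.2 | 12.7 |

(standard deviation of a reading: 1 percentage point)

- ochre: change nothing and wait 15 d more
- teal: at 8.0 d take out 90 % of the ring then present, then wait 15 d
- grey: at 8.0 d raise the temperature by 15 K, then wait 15 d
- violet: at 8.0 d add substrate, 50.0 % of the amount charged, then wait 15 d

- what is taken out of ring is counted as made
- the earlier runs do not show what temperature does; that part of a forecast is a guess
- additions bring no volume worth counting

- ring, in percent of the substrate first charged, at 8.0 d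
- what to do for the largest gain in ring; "none" if nothing gains more than 2 percentage points (ochre / teal / grey / violet / none)
- ring present, with what was taken out counted in, in percent of the substrate first charged, after teal
- ring present, with what was taken out counted in, in percent of the substrate first charged, after grey

- The inputs that could matter for ring at 8.0 d are the last two values of the unseen share in Thursday's flask and the [substrate] then present. A value at 6.00 d that is off by 1 percentage point moves the result by 1.7 points, and one at 3.00 d moves it by 0.67 points. The [substrate] still present at 8.0 d is taken here to lie between zero and the last reading, 2.0 %, a band of like width.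
- Wednesday's readings, at half the charge, do not enter this reckoning.
- In Thursday's flask the unseen share read 71.8 % at 0.500 d and 56.4 % at 3.00 d, so it first fell and part of it returned. It then rose to 65.8 % at 6.00 d.
- Carrying that last rise forward in a straight line gives the projected unseen share, the part of the charge outside ring and substrate at the asked time: 72.1 %.
- The reckoning made here therefore puts ring between 25.9 % and 27.9 %. Thursday's readings, which end at 6.00 d, do not tell whether the late unseen share can return.
- The forecast differs: ring 24 % (range 20 % to 29 %), a central value below that band. It chooses teal, with 22.5 % after teal and 1 % after grey, on the ground that “Heating speeds the loss, so grey leaves almost nothing”.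
- The flask gives ring 26.6 % at 8.0 d, and the best choice is grey, gaining 20 points: 47.0 % after grey, 38.7 % after teal.

    2 substrate ⇌ open dimer (K = 25.0 M⁻¹, k = 2.20 M⁻¹ h⁻¹, Ea = 73.0 kJ mol⁻¹, ΔH = 12.0 kJ mol⁻¹)
    substrate → ring (k = 0.0560 h⁻¹, Ea = 92.0 kJ mol⁻¹)
    substrate ⇌ dormant form (K = 19.0, k = 0.0200 h⁻¹, Ea = 104 kJ mol⁻¹, ΔH = −2.00 kJ mol⁻¹)
    ring ⇌ isomer of the product (K = 3.10, k = 0.0120 h⁻¹, Ea = 94.0 kJ mol⁻¹, ΔH = −47.0 kJ mol⁻¹)
    (constants at 5 °C)

- The unseen share of the flask at 8.0 d comes to 72.9 %, mostly isomer of the product 49.3 % and dormant form 23.4 %. Grey ends above the 27.9 % left outside the projected unseen share, so unseen material came back into ring. In the flask, each step taken net, ring is made 2.10 times as fast as it is used up at 1.74 d, but that ratio is 0.240 at 8.00 d. The same charge run at 20 °C has an unseen share of 55.8 % at 8.0 d, with isomer of the product at 47.9 % and dormant form at 7.98 %.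

The numbers in the tables were computed with constants of no real substance.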